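**Retrosynthetic overview**
1. 13 ⇐ 12: last step, a tin-hydride radical cascade from the C3 chloride forms C3–C2′ (seven-membered bridge of the homoadamantane cage) and then C3′–C2″ (cyclopentane).
2. 12 ⇐ 11: ring B by cationic C8–C1 closure of the isopropenyl group onto the benzoyl-bearing enol carbon, with C3 and C5 already quaternary.
3. 11 ⇐ 9 ⇐ 7: C3 quaternised by prenylation; before that the key step, a palladium-catalysed, ligand-controlled dearomative geranylation of the fully aromatic 7 that creates the C5 quaternary stereocentre.
4. 7 ⇐ 4 + 6 and 4 ⇐ phloroglucinol + benzoyl chloride: C7 comes from (S)-lavandulol; one chlorine blocks C3 while the ring is aromatic and later serves as the radical trigger.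
5. Ring order: phloroglucinol ring (becomes ring A) → ring B → seven-membered bridge → cyclopentane.

Locants used throughout: C1 (benzoyl), C2, C3, C4, C5 (geranyl) and C9 are the six carbons of the original phloroglucinol ring; C6–C7–C8 and C1′–C3′ come from lavandulol; C1″–C3″ are the prenyl group on C3. In this numbering the target is (1S,3S,5R,7R,2′S,2″S).
Assumption: (S)-lavandulol is bought as the single enantiomer (otherwise obtained by lipase resolution of the commercial racemate).
Assumption: in step 5 the ligand enantiomer used is the one that favours the C5 configuration of 9.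

**Step 1**
Reactants: 1 phloroglucinol; 2 benzoyl chloride
Product: 3 2,4,6-trihydroxybenzophenone
Conditions: AlCl3, PhNO2, 60 °C
Reagents that add atoms: none
Why: Friedel–Crafts C-acylation of the very electron-rich triol stops after one benzoyl group because the product is deactivated; no stereocentre is formed.

**Step 2**
Reactants: 3 2,4,6-trihydroxybenzophenone
Product: 4 3-chloro-2,4,6-trihydroxybenzophenone
Conditions: SO2Cl2 (1.0 equiv), CHCl3/Et2O, 0 °C
Reagents that add atoms: sulfuryl chloride, O=S(=O)(Cl)Cl
Why: Electrophilic aromatic chlorination at one of the two equivalent free ring carbons gives the monochloride (no stereocentre), and the chlorine keeps C3 from being alkylated in steps 4 and 5.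

**Step 3**
Reactants: 5 (S)-lavandulol
Product: 6 (S)-lavandulyl trifluoromethanesulfonate
Conditions: Tf2O, 2,6-lutidine, CH2Cl2, −78 °C; used crude
Reagents that add atoms: trifluoromethanesulfonic anhydride, O=S(=O)(OS(=O)(=O)C(F)(F)F)C(F)(F)F
Why: O-Sulfonylation of the primary alcohol activates the β-branched carbon for SN2 without touching the stereocentre, which becomes C7 of the target.

**Step 4**
Reactants: 4 3-chloro-2,4,6-trihydroxybenzophenone; 6 (S)-lavandulyl trifluoromethanesulfonate
Product: 7 3-chloro-2,4,6-trihydroxy-5-[(2R)-5-methyl-2-(prop-1-en-2-yl)hex-4-en-1-yl]benzophenone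
Conditions: LiN(SiMe3)2 (3.0 equiv), THF, −78 °C; then 6, −78 to 0 °C
Reagents that add atoms: none
Why: SN2 C-alkylation of the lithium phenolate at C5, the only unsubstituted ring carbon, followed by re-aromatisation; C7 is untouched (the label changes from S to R only because the ring carbon replaces oxygen in the priority order).

**Step 5 (key step)**
Reactants: 7 (the aromatic compound of step 4); 8 geranyl acetate
Product: 9 4-benzoyl-2-chloro-6-[(2E)-3,7-dimethylocta-2,6-dienyl]-3,5-dihydroxy-6-[(2R)-5-methyl-2-(prop-1-en-2-yl)hex-4-enyl]cyclohexa-2,4-dien-1-one (ring carbon 6 = C5, configured as in 13)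
Conditions: Pd2(dba)3 (2.5 mol %), DACH-phenyl Trost ligand (7.5 mol %, whichever enantiomer leads to 9), Et3N (1.2 equiv), CH2Cl2, 0 °C to rt
Reagents that add atoms: none
Why: Proposed new method: a ligand-controlled Tsuji–Trost allylation in which the triethylammonium phenolate of 7 attacks the less hindered terminus of the π-geranyl–palladium complex through C5, the only ring carbon flanked by two oxygens and not deactivated by chlorine or benzoyl, so that the arene becomes a cross-conjugated enolised triketone and the C5 quaternary centre is set by delivery of the geranyl group to one face inside the chiral ligand pocket (the remote C7 centre exerting little bias), the closest known reactions being the palladium-catalysed dearomative C-allylation of acylphloroglucinols and the asymmetric, linear-selective geranylation of prochiral carbon nucleophiles with diamine-derived bisphosphine ligands.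

**Step 6**
Reactants: 9 (the dearomatised dienone of step 5); 10 prenyl bromide
Product: 11 2-benzoyl-6-chloro-4-geranyl-3-hydroxy-4-[(2R)-lavandulyl]-6-prenylcyclohex-2-ene-1,5-dione (C5 and C7 as in 13; both epimers at the chlorine-bearing C3)
Conditions: LiN(SiMe3)2 (2.1 equiv), THF/PhMe, −78 °C; then 10, −78 to 0 °C
Reagents that add atoms: none
Why: Dianion C-alkylation in which the last-formed, less stabilised chloro-diketone enolate reacts at C3 while the benzoyl triketone enolate stays inert; the new C3 centre forms as an epimer mixture that does not matter because C3 becomes a planar radical in step 8.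

**Step 7**
Reactants: 11 (the C3-chloro, C3-prenyl monocycle of step 6)
Product: 12 1-benzoyl-3-chloro-5-geranyl-8,8-dimethyl-3,7-diprenylbicyclo[3.3.1]nonane-2,4,9-trione (7-prenyl endo, that is syn to C3; C1, C5, C7 as in 13; both C3 epimers)
Conditions: HCO2H (neat), 40 °C
Reagents that add atoms: none
Why: Cationic cyclisation (intramolecular Friedel–Crafts-type C-alkylation of an enol) in which formic acid protonates the 1,1-disubstituted alkene to the tertiary C8 cation, which on carbon can only be captured by C1 because C3 and C5 are quaternary (O-capture and elimination are reversible), and since C5 and C7 are already fixed the tether dictates both the new C1 centre and the endo orientation of the C7 prenyl group, ring B closing through a boat-like transition state.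

**Step 8**
Reactants: 12 (the bicyclic chloride of step 7)
Product: 13 CNP0155129.3 (the target)
Conditions: Bu3SnH (1.3 equiv, slow addition), AIBN (0.2 equiv), PhH, 80 °C
Reagents that add atoms: none
Why: Tin-hydride radical cascade in which chlorine abstraction from either C3 epimer gives the same planar electrophilic C3 radical, which adds 7-exo-trig to C2′ of the endo prenyl arm held under ring A (only that face is reachable, which fixes C3 and, through a chair-like transition state, C2′), after which the tertiary C3′ radical closes 5-exo-trig onto the C3 prenyl group with the incipient 2-propyl radical pseudo-equatorial (setting C2″) and the chain ends by hydrogen transfer from Bu3SnH.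

**Compound list**
1 | phloroglucinol (benzene-1,3,5-triol) | Oc1cc(O)cc(O)c1 | starting material
2 | benzoyl chloride | O=C(Cl)c1ccccc1 | starting material
3 | 2,4,6-trihydroxybenzophenone | O=C(c1ccccc1)c1c(O)cc(O)cc1O | intermediate
4 | 3-chloro-2,4,6-trihydroxybenzophenone | O=C(c1ccccc1)c1c(O)cc(O)c(Cl)c1O | intermediate
5 | (S)-lavandulol, (2S)-5-methyl-2-(prop-1-en-2-yl)hex-4-en-1-ol | OC[C@@H](CC=C(C)C)C(C)=C | starting material
6 | (S)-lavandulyl trifluoromethanesulfonate | O=S(=O)(OC[C@@H](CC=C(C)C)C(C)=C)C(F)(F)F | intermediate
7 | 3-chloro-2,4,6-trihydroxy-5-[(2R)-lavandulyl]benzophenone | O=C(c1ccccc1)c1c(O)c(Cl)c(O)c(C[C@@H](CC=C(C)C)C(C)=C)c1O | intermediate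
8 | geranyl acetate, (2E)-3,7-dimethylocta-2,6-dienyl acetate | CC(C)=CCC/C(C)=C/COC(C)=O | starting material
9 | 4-benzoyl-2-chloro-6-geranyl-3,5-dihydroxy-6-[(2R)-lavandulyl]cyclohexa-2,4-dien-1-one, C5 as in 13 | CC(C)=CCC/C(C)=C/C[C@@]1(C[C@@H](CC=C(C)C)C(C)=C)C(=O)C(Cl)=C(O)C(C(=O)c2ccccc2)=C1O | intermediate
10 | prenyl bromide (1-bromo-3-methylbut-2-ene) | CC(C)=CCBr | starting material
11 | 2-benzoyl-6-chloro-4-geranyl-3-hydroxy-4-[(2R)-lavandulyl]-6-prenylcyclohex-2-ene-1,5-dione, C5 as in 13, C3 epimer mixture (C3 left undefined in the SMILES) | CC(C)=CCC/C(C)=C/C[C@@]1(C[C@@H](CC=C(C)C)C(C)=C)C(=O)C(Cl)(CC=C(C)C)C(=O)C(C(=O)c2ccccc2)=C1O | intermediate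
12 | 1-benzoyl-3-chloro-5-geranyl-8,8-dimethyl-3,7-diprenylbicyclo[3.3.1]nonane-2,4,9-trione, 7-prenyl endo, C1, C5, C7 as in 13, C3 epimer mixture (C3 left undefined in the SMILES) | CC(C)=CCC/C(C)=C/C[C@@]12C[C@@H](CC=C(C)C)C(C)(C)[C@](C(=O)c3ccccc3)(C2=O)C(=O)C(Cl)(CC=C(C)C)C1=O | intermediate
13 | CNP0155129.3: the trione core of 12 with C3 bonded to C2′ (bridge C7–C1′–C2′–C3) and C3′ bonded to C2″ (cyclopentane C3–C1″–C2″–C3′–C2′, isopropyl on C2″); (1S,3S,5R,7R,2′S,2″S) | CC(C)=CCC/C(C)=C/C[C@@]12C[C@H]3C[C@H]4C(C)(C)[C@H](C(C)C)C[C@]4(C1=O)C(=O)[C@@](C(=O)c1ccccc1)(C2=O)C3(C)C | target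

**Totals and risks**
Total step count: 8. Longest linear sequence: 7 steps (steps 1, 2, 4, 5, 6, 7, 8); step 3 is a one-step side branch.

The three steps most likely to fail:

Step 7. The boat-like closure through the poorly nucleophilic benzoyl-bearing carbon may lose to O-cyclisation, to cation–olefin reaction with the geranyl group or to formate addition. Fallback, setting out from 11 and returning at 12: only the isopropenyl group of 11 is hydrochlorinated under cobalt-hydride hydrogen-atom-transfer conditions (Co(BF4)2·6H2O with a salicylaldimine ligand, TsCl, PhSiH3, t-BuOOH, EtOH, rt; 1,1-disubstituted alkenes react well ahead of trisubstituted ones) to give the tertiary chloride in which the isopropenyl group of 11 has become a 2-chloropropan-2-yl group F3. AgOSO2CF3 with 2,6-di-tert-butylpyridine in CH2Cl2 at −40 °C then ionises only this chloride (the C3 chloride, α to two carbonyl groups, does not ionise). The C8 cation is trapped by C1 in an aprotic medium in which the other alkenes are never protonated, giving 12.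

Step 5. The catalyst may give poor site selectivity (O- versus C-allylation), some loss of the E geometry, or a low diastereomer ratio at C5. Fallback, setting out from 4 and returning at 9: the order of the two C5 substituents is reversed. Compound 4 is C-geranylated at its free ring carbon (geranyl bromide, 10% aqueous KOH, 0 °C) to 3-chloro-5-[(2E)-geranyl]-2,4,6-trihydroxybenzophenone F1. The lithium trianion of F1 is then dearomatised with triflate 6 (LiN(SiMe3)2, THF, −78 to 0 °C). This gives 9 together with the C5 epimer of 9 F2, roughly 1:1. The pair is separated by preparative HPLC, or carried on together, in which case the epimer ends as a 7-exo isomer of 12 that cannot cyclise in step 8 and is removed there. Enantiopurity is not at risk because C7 comes from (S)-lavandulol.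

Step 8. Tin hydride may reduce the C3 radical before the 7-exo closure, chlorine abstraction may be sluggish, or the two new centres may form with the wrong relative configuration. Fallback, setting out from 12 and returning at 13: the chloride is removed with Zn dust in AcOH at rt to give 1-benzoyl-5-geranyl-4-hydroxy-8,8-dimethyl-3,7-diprenylbicyclo[3.3.1]non-3-ene-2,9-dione (7-prenyl endo; C1, C5, C7 as in 13) F4. The C3 radical is then generated oxidatively from this enol with Mn(OAc)3·2H2O in EtOH at 60 °C. No fast hydrogen donor is present, so both cyclisations precede termination, and the final tertiary radical takes hydrogen from the solvent to give 13.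

**Further compounds**
F1 | step 5 | 3-chloro-5-[(2E)-geranyl]-2,4,6-trihydroxybenzophenone | O=C(c1ccccc1)c1c(O)c(Cl)c(O)c(C/C=C(C)/CCC=C(C)C)c1O
F2 | step 5 | C5 epimer of 9 | CC(C)=CCC/C(C)=C/C[C@]1(C[C@@H](CC=C(C)C)C(C)=C)C(=O)C(Cl)=C(O)C(C(=O)c2ccccc2)=C1O
F3 | step 7 | tertiary chloride of 11 (2-chloropropan-2-yl in place of isopropenyl on C7; C3 epimer mixture) | CC(C)=CCC/C(C)=C/C[C@@]1(C[C@@H](CC=C(C)C)C(C)(C)Cl)C(=O)C(Cl)(CC=C(C)C)C(=O)C(C(=O)c2ccccc2)=C1O
F4 | step 8 | 1-benzoyl-5-geranyl-4-hydroxy-8,8-dimethyl-3,7-diprenylbicyclo[3.3.1]non-3-ene-2,9-dione, 7-prenyl endo | CC(C)=CCC/C(C)=C/C[C@@]12C[C@@H](CC=C(C)C)C(C)(C)[C@](C(=O)c3ccccc3)(C2=O)C(=O)C(CC=C(C)C)=C1O
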